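**Plan**
1. Enabling feature: C3 of ring C carries the 4-hydroxyphenyl ring B and sits next to the C4 ketone on ring A. C3 can therefore be the exocyclic carbon of a ring B para-quinone methide, and C4 the acyl anion of a ring A aldehyde.
2. Cuts, in order: O–Si at C7; C3–C4 (opens ring C); C3–S of a benzylic sulfone that stores the methide; the aryl–prenyl bonds at C6 and C3'; the O1–C2 ether bond.
3. Forward: two bromophenols (rings A and B) are joined through O1–C2 by Williamson alkylation. Both prenyl groups go on in one twofold Stille coupling, and the C3 ketone is taken through the carbinol to the sulfone.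
4. Ring C is the only ring built. It closes in the penultimate step by carbene-catalysed 1,6-addition of the aldehyde to the methide.
5. Stereochemistry: the sulfone is racemic and its centre is flattened in the methide. (S)-C3 comes from the chiral triazolylidene alone and is kept away from base afterwards.

Key step: step 9

Abbreviations: prenyl = 3-methylbut-2-enyl; TIPS = triisopropylsilyl; MOM = methoxymethyl.

Assumption: the sense of induction in this new ring closure cannot be read from precedent, so the (5aR,10bS) triazolium salt (F[B-](F)(F)F.Fc1c(F)c(F)c(F)c(F)c1-[n+]1cn2c(n1)CO[C@@H]1Cc3ccccc3[C@@H]12) is written; both enantiomers are commercial, and the antipode is used if a first run should give the (R)-ketone.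

**Step 1**
Reactants: 1 5-bromo-2,4-dihydroxybenzaldehyde
Product: 2 5-bromo-2-hydroxy-4-(triisopropylsilyloxy)benzaldehyde
Conditions: TIPSCl, imidazole, CH2Cl2, 0 °C to rt
Reagents that add atoms: triisopropylsilyl chloride, CC(C)[Si](Cl)(C(C)C)C(C)C
Why: Phenol silylation is selective because the 2-OH is locked in a hydrogen bond to the formyl oxygen, so the free and more acidic 4-OH reacts, and the bulky TIPS group is chosen to outlast carbonate, hot Stille conditions, borohydride and dilute acid.

**Step 2**
Reactants: 3 3'-bromo-4'-hydroxyacetophenone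
Product: 4 1-[3-bromo-4-(methoxymethoxy)phenyl]ethanone
Conditions: MOMCl, i-Pr2NEt, CH2Cl2, 0 °C to rt
Reagents that add atoms: chloromethyl methyl ether, COCCl
Why: Methoxymethylation (acetal protection of a phenol) stops the acidic ring B phenol from alkylating itself in step 4, and the group tolerates base, palladium and hydride.

**Step 3**
Reactants: 4 1-[3-bromo-4-(methoxymethoxy)phenyl]ethanone
Product: 6 2-bromo-1-[3-bromo-4-(methoxymethoxy)phenyl]ethanone, via trimethylsilyl enol ether 5 (not isolated)
Conditions: TMSOTf, Et3N, CH2Cl2, 0 °C; then NBS, 0 °C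
Reagents that add atoms: N-bromosuccinimide, O=C1CCC(=O)N1Br; trimethylsilyl triflate, C[Si](C)(C)OS(=O)(=O)C(F)(F)F (silyl group of 5 only)
Why: Soft enolisation to the silyl enol ether followed by electrophilic bromination gives clean monobromination without HBr that would attack the acetal, and it is placed before any prenyl alkene is present, so no olefin competes for the bromine.

**Step 4**
Reactants: 2 5-bromo-2-hydroxy-4-(triisopropylsilyloxy)benzaldehyde; 6 2-bromo-1-[3-bromo-4-(methoxymethoxy)phenyl]ethanone
Product: 7 5-bromo-2-{2-[3-bromo-4-(methoxymethoxy)phenyl]-2-oxoethoxy}-4-(triisopropylsilyloxy)benzaldehyde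
Conditions: K2CO3, acetone, rt
Reagents that add atoms: none
Why: In this Williamson ether synthesis the very reactive phenacyl bromide alkylates the chelated 2-OH at room temperature, below the threshold of the Rap–Stoermer aldol condensation to a 2-aroylbenzofuran, and ethers of this type are routinely isolated.

**Step 5**
Reactants: 7 dibromo keto aldehyde; 8 tributyl(3-methylbut-2-enyl)stannane (2.6 equiv)
Product: 10 2-{2-[4-(methoxymethoxy)-3-prenylphenyl]-2-oxoethoxy}-5-prenyl-4-(triisopropylsilyloxy)benzaldehyde, via ring B monoprenyl bromide 9 (not isolated)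
Conditions: Pd(PPh3)4 (10 mol %), toluene, 105 °C, Ar
Reagents that add atoms: tributyl(3-methylbut-2-enyl)stannane 8, CCCC[Sn](CCCC)(CCCC)CC=C(C)C
Why: The twofold Stille coupling is neutral and so spares aldehyde, ketone, acetal and silyl ether, and the prenyl group should arrive through its unsubstituted terminus because reductive elimination from the aryl(prenyl)palladium species takes place at the less hindered allyl carbon.

**Step 6**
Reactants: 10 diprenyl keto aldehyde
Product: 13 rac-2-{2-hydroxy-2-[4-(methoxymethoxy)-3-prenylphenyl]ethoxy}-5-prenyl-4-(triisopropylsilyloxy)benzaldehyde, via keto dimethyl acetal 11 (not isolated), via hydroxy dimethyl acetal 12 (not isolated)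
Conditions: CeCl3·7H2O (0.4 equiv), HC(OMe)3, MeOH, rt; NaBH4, 0 °C; then 1 M HCl, THF, 0 °C to rt
Reagents that add atoms: trimethyl orthoformate, COC(OC)OC (methoxy groups of 11 and 12 only); water, O (formyl oxygen of 13)
Why: In the Luche in situ protection protocol, lanthanide-catalysed acetalisation picks the aldehyde over the aryl ketone, borohydride then meets only the ketone and dilute acid returns the very labile electron-rich acetal to the aldehyde; the carbinol centre forms racemic, which is harmless because it is planarised in step 9.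

**Step 7**
Reactants: 13 racemic hydroxy aldehyde; 14 sodium benzenesulfinate
Product: 16 rac-2-{2-[4-(methoxymethoxy)-3-prenylphenyl]-2-(phenylsulfonyl)ethoxy}-5-prenyl-4-(triisopropylsilyloxy)benzaldehyde, via benzylic mesylate 15 (not isolated)
Conditions: MsCl, Et3N, CH2Cl2, −10 °C; aqueous wash; then 14, DMF, rt
Reagents that add atoms: sodium benzenesulfinate 14, [Na+].[O-]S(=O)c1ccccc1; methanesulfonyl chloride, CS(=O)(=O)Cl (mesyl group of 15 only)
Why: This is the classical sulfone synthesis by alkylation of a sulfinate salt, in which the para-alkoxy group activates the benzylic mesylate, the soft and weakly basic sulfinate substitutes through sulfur without elimination, and any O-alkylated ester should revert to the more stable sulfone.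

**Step 8**
Reactants: 16 racemic MOM-protected sulfone
Product: 17 rac-2-[2-(4-hydroxy-3-prenylphenyl)-2-(phenylsulfonyl)ethoxy]-5-prenyl-4-(triisopropylsilyloxy)benzaldehyde
Conditions: 3 M aq HCl, MeOH–THF, rt to 40 °C
Reagents that add atoms: none
Why: Acid-catalysed acetal cleavage of aryl MOM ethers under these dilute conditions is standard practice on prenylated phenols, while the aryl TIPS ether (very slow to cleave in acid) and the electron-withdrawing sulfone, which suppresses benzylic ionisation, stay intact.

**Step 9**
Reactants: 17 racemic hydroxy sulfone aldehyde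
Product: 19 (3S)-3-(4-hydroxy-3-prenylphenyl)-6-prenyl-7-(triisopropylsilyloxy)chroman-4-one, via para-quinone methide aldehyde 18 (not isolated)
Conditions: (5aR,10bS)-2-(pentafluorophenyl)-5a,10b-dihydro-4H,6H-indeno[2,1-b][1,2,4]triazolo[4,3-d][1,4]oxazin-2-ium tetrafluoroborate (15 mol %), powdered K2CO3 (1.15 equiv), 4 Å MS, toluene (0.02 M), 0 °C, Ar; cold pH 5 buffer work-up
Reagents that add atoms: none
Why: Proposed new method: carbonate deprotonates the ring B phenol (far more acidic than the α-sulfonyl C–H), the phenoxide expels benzenesulfinate by 1,6-elimination to give methide 18, and in parallel the triazolylidene adds to the ring A formyl group and after proton transfer becomes a carbene-bound enaminol (Breslow type) whose nucleophilic carbon attacks the exocyclic methide carbon C3, after which rearomatisation of ring B and expulsion of the carbene deliver the C4 ketone. The closest known reaction types are the enantioselective intramolecular Stetter reaction of O-tethered salicylaldehydes, which gives 3-substituted chroman-4-ones through the same O1–C2 tether, and the intermolecular carbene-catalysed 1,6-addition of aldehydes to stable, hindered para-quinone methides; what has not been shown is their union on a transient, unhindered methide that bears hydrogens on the neighbouring carbon. Ring C closes in a 6-exo-trig mode, because the attacked C3=C1' bond lies outside the forming ring and only C3 becomes a ring member. C3 is the only new stereocentre and is catalyst-controlled: the fused aminoindanol backbone blocks one face of the enaminol, the short tether leaves one approach of the methide to the open face, and the E/Z isomerism of 18 is erased on rearomatisation, so both enantiomers of 17 converge on (S)-19. The step needs C–C closure to beat tautomerisation of 18 to the styryl aryl ether, loss of the ring A phenoxide from 17 and intermolecular phenol or carbene addition at C3; the two-atom tether, high dilution, slow heterogeneous release of 18 and reversible re-addition of sulfinate keep free methide scarce, and β-aryloxy para-quinone methides of the lignin type are known to persist in solution long enough for nucleophiles to add. The acidic C3–H of 19 is protected because the base is insoluble, used in slight excess only and consumed by the liberated sulfinic acid as the reaction runs at 0 °C.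

**Step 10**
Reactants: 19 (S)-isoflavanone TIPS ether
Product: 20 (3S)-7-hydroxy-3-[4-hydroxy-3-(3-methylbut-2-enyl)phenyl]-6-(3-methylbut-2-enyl)-2,3-dihydro-4H-chromen-4-one (target)
Conditions: TBAF (1.2 equiv), AcOH (2.4 equiv), THF, 0 °C
Reagents that add atoms: none
Why: Fluoride-mediated desilylation is fast here because the silyl ether is para to the C4 ketone, and the excess acetic acid protonates the phenoxide at once and keeps the medium too weakly basic to enolise C3, so the (S) configuration should be retained.

**Compound list**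
1 | 5-bromo-2,4-dihydroxybenzaldehyde | O=Cc1cc(Br)c(O)cc1O | starting material
2 | 5-bromo-2-hydroxy-4-(triisopropylsilyloxy)benzaldehyde | O=Cc1cc(Br)c(O[Si](C(C)C)(C(C)C)C(C)C)cc1O | intermediate
3 | 3'-bromo-4'-hydroxyacetophenone | CC(=O)c1ccc(O)c(Br)c1 | starting material
4 | 1-[3-bromo-4-(methoxymethoxy)phenyl]ethanone | CC(=O)c1ccc(OCOC)c(Br)c1 | intermediate
5 | {1-[3-bromo-4-(methoxymethoxy)phenyl]ethenyloxy}trimethylsilane (not isolated) | C=C(O[Si](C)(C)C)c1ccc(OCOC)c(Br)c1 | intermediate
6 | 2-bromo-1-[3-bromo-4-(methoxymethoxy)phenyl]ethanone | O=C(CBr)c1ccc(OCOC)c(Br)c1 | intermediate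
7 | 5-bromo-2-{2-[3-bromo-4-(methoxymethoxy)phenyl]-2-oxoethoxy}-4-(triisopropylsilyloxy)benzaldehyde | O=Cc1cc(Br)c(O[Si](C(C)C)(C(C)C)C(C)C)cc1OCC(=O)c1ccc(OCOC)c(Br)c1 | intermediate
8 | tributyl(3-methylbut-2-enyl)stannane | CCCC[Sn](CCCC)(CCCC)CC=C(C)C | starting material
9 | 5-bromo-2-{2-[4-(methoxymethoxy)-3-prenylphenyl]-2-oxoethoxy}-4-(triisopropylsilyloxy)benzaldehyde (not isolated) | O=Cc1cc(Br)c(O[Si](C(C)C)(C(C)C)C(C)C)cc1OCC(=O)c1ccc(OCOC)c(CC=C(C)C)c1 | intermediate
10 | 2-{2-[4-(methoxymethoxy)-3-prenylphenyl]-2-oxoethoxy}-5-prenyl-4-(triisopropylsilyloxy)benzaldehyde | O=Cc1cc(CC=C(C)C)c(O[Si](C(C)C)(C(C)C)C(C)C)cc1OCC(=O)c1ccc(OCOC)c(CC=C(C)C)c1 | intermediate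
11 | dimethyl acetal of 10 (not isolated) | COC(OC)c1cc(CC=C(C)C)c(O[Si](C(C)C)(C(C)C)C(C)C)cc1OCC(=O)c1ccc(OCOC)c(CC=C(C)C)c1 | intermediate
12 | racemic carbinol dimethyl acetal (not isolated) | COC(OC)c1cc(CC=C(C)C)c(O[Si](C(C)C)(C(C)C)C(C)C)cc1OCC(O)c1ccc(OCOC)c(CC=C(C)C)c1 | intermediate
13 | rac-2-{2-hydroxy-2-[4-(methoxymethoxy)-3-prenylphenyl]ethoxy}-5-prenyl-4-(triisopropylsilyloxy)benzaldehyde | O=Cc1cc(CC=C(C)C)c(O[Si](C(C)C)(C(C)C)C(C)C)cc1OCC(O)c1ccc(OCOC)c(CC=C(C)C)c1 | intermediate
14 | sodium benzenesulfinate | [Na+].[O-]S(=O)c1ccccc1 | starting material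
15 | racemic benzylic mesylate of 13 (not isolated) | O=Cc1cc(CC=C(C)C)c(O[Si](C(C)C)(C(C)C)C(C)C)cc1OCC(OS(C)(=O)=O)c1ccc(OCOC)c(CC=C(C)C)c1 | intermediate
16 | rac-2-{2-[4-(methoxymethoxy)-3-prenylphenyl]-2-(phenylsulfonyl)ethoxy}-5-prenyl-4-(triisopropylsilyloxy)benzaldehyde | O=Cc1cc(CC=C(C)C)c(O[Si](C(C)C)(C(C)C)C(C)C)cc1OCC(c1ccc(OCOC)c(CC=C(C)C)c1)S(=O)(=O)c1ccccc1 | intermediate
17 | rac-2-[2-(4-hydroxy-3-prenylphenyl)-2-(phenylsulfonyl)ethoxy]-5-prenyl-4-(triisopropylsilyloxy)benzaldehyde | O=Cc1cc(CC=C(C)C)c(O[Si](C(C)C)(C(C)C)C(C)C)cc1OCC(c1ccc(O)c(CC=C(C)C)c1)S(=O)(=O)c1ccccc1 | intermediate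
18 | 2-[2-(4-oxo-3-prenylcyclohexa-2,5-dien-1-ylidene)ethoxy]-5-prenyl-4-(triisopropylsilyloxy)benzaldehyde, E/Z mixture (not isolated) | O=Cc1cc(CC=C(C)C)c(O[Si](C(C)C)(C(C)C)C(C)C)cc1OCC=C1C=CC(=O)C(CC=C(C)C)=C1 | intermediate
19 | (3S)-3-(4-hydroxy-3-prenylphenyl)-6-prenyl-7-(triisopropylsilyloxy)chroman-4-one | CC(C)=CCc1cc([C@H]2COc3cc(O[Si](C(C)C)(C(C)C)C(C)C)c(CC=C(C)C)cc3C2=O)ccc1O | intermediate
20 | (3S)-7-hydroxy-3-[4-hydroxy-3-(3-methylbut-2-enyl)phenyl]-6-(3-methylbut-2-enyl)-2,3-dihydro-4H-chromen-4-one | CC(C)=CCc1cc([C@H]2COc3cc(O)c(CC=C(C)C)cc3C2=O)ccc1O | target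

**Total step count:** 10
**Longest linear sequence:** 9 steps (3 to 20, steps 2–10)

**Steps most likely to fail**

Step 9. Several processes could spoil the closure:
- tautomerisation of the transient methide before the ring closes;
- capture of the carbene at C3;
- weak facial discrimination;
- base-induced loss of configuration after closure.

The fallback uses known chemistry only, sets out from keto aldehyde 10 and comes back at 19. An achiral triazolium salt with Et3N forms the same C3–C4 bond by the intramolecular crossed aldehyde–ketone benzoin reaction and should give the racemic 3-hydroxyisoflavanone F1. SOCl2 in pyridine dehydrates it across C2–C3 to the isoflavone F2. Asymmetric transfer hydrogenation with RuCl[(S,S)-TsDPEN](p-cymene) in HCO2H/Et3N reduces the C2–C3 double bond. It then reduces the ketone under dynamic kinetic resolution of the configurationally labile ketone, giving the cis-(3S,4S)-isoflavan-4-ol F3 with the prenyl alkenes untouched. Dess–Martin periodinane reoxidises C4 without involving C3 and gives the (S)-isoflavanone MOM ether F4. Dilute HCl in MeOH at room temperature frees the ring B phenol to give 19.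

Step 6. Incomplete or reversible acetalisation of the electron-rich aldehyde would let borohydride reduce the formyl group as well. The fallback sets out from 10 and comes back at 13. NaBH4 in MeOH–THF reduces both carbonyl groups on purpose to the racemic diol F5. Catalytic TEMPO with PhI(OAc)2 in CH2Cl2, which discriminates strongly between primary and secondary alcohols, then reoxidises only the primary benzylic alcohol to the aldehyde.

Step 5. Three processes could erode the twofold coupling: sluggish oxidative addition next to the bulky silyl ether, transfer of the prenyl group through its substituted terminus, and addition of the stannane to the aldehyde. The fallback sets out from 7 and comes back at 10 and builds the prenyl groups in two stages. The smaller, regiochemically unambiguous allyltributylstannane is coupled with Pd(PPh3)4 to give the diallyl keto aldehyde F6. Cross metathesis with excess 2-methylbut-2-ene and the second-generation Grubbs catalyst in CH2Cl2 at 40 °C converts both allyl groups into prenyl groups.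

**Further compounds**
F1 | step 9 | rac-3-hydroxy-3-[4-(methoxymethoxy)-3-prenylphenyl]-6-prenyl-7-(triisopropylsilyloxy)chroman-4-one | CC(C)=CCc1cc(C2(O)COc3cc(O[Si](C(C)C)(C(C)C)C(C)C)c(CC=C(C)C)cc3C2=O)ccc1OCOC
F2 | step 9 | 3-[4-(methoxymethoxy)-3-prenylphenyl]-6-prenyl-7-(triisopropylsilyloxy)-4H-chromen-4-one | CC(C)=CCc1cc(-c2coc3cc(O[Si](C(C)C)(C(C)C)C(C)C)c(CC=C(C)C)cc3c2=O)ccc1OCOC
F3 | step 9 | (3S,4S)-3-[4-(methoxymethoxy)-3-prenylphenyl]-6-prenyl-7-(triisopropylsilyloxy)chroman-4-ol (cis) | CC(C)=CCc1cc([C@H]2COc3cc(O[Si](C(C)C)(C(C)C)C(C)C)c(CC=C(C)C)cc3[C@H]2O)ccc1OCOC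
F4 | step 9 | (3S)-3-[4-(methoxymethoxy)-3-prenylphenyl]-6-prenyl-7-(triisopropylsilyloxy)chroman-4-one | CC(C)=CCc1cc([C@H]2COc3cc(O[Si](C(C)C)(C(C)C)C(C)C)c(CC=C(C)C)cc3C2=O)ccc1OCOC
F5 | step 6 | rac-2-[2-(hydroxymethyl)-4-prenyl-5-(triisopropylsilyloxy)phenoxy]-1-[4-(methoxymethoxy)-3-prenylphenyl]ethanol | OCc1cc(CC=C(C)C)c(O[Si](C(C)C)(C(C)C)C(C)C)cc1OCC(O)c1ccc(OCOC)c(CC=C(C)C)c1
F6 | step 5 | 5-allyl-2-{2-[3-allyl-4-(methoxymethoxy)phenyl]-2-oxoethoxy}-4-(triisopropylsilyloxy)benzaldehyde | O=Cc1cc(CC=C)c(O[Si](C(C)C)(C(C)C)C(C)C)cc1OCC(=O)c1ccc(OCOC)c(CC=C)c1
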